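**Retrosynthetic overview**
1. The C8=C9 E-olefin is made last by cross-metathesis of allyl dioxane 18 (fragment 1) with tertiary allylic alcohol 24 (fragment 2); C1 is then desilylated and oxidised to the acid.
2. Fragment 2 comes from dihydro-β-ionone (cyclohexene ring bought intact): E-allylic alcohol, Sharpless epoxidation, epoxy iodide, zinc opening (sets C10).
3. The 1,2-dioxane is closed at O–C3 by 6-exo SN2 of a C6 hydroperoxide on a C3 mesylate (inversion); the C6–OOH comes from Lewis-acid perhydrolysis of a 2,2-disubstituted oxetane (inversion), and the freed C8 alcohol becomes the allyl group.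
4. C3 is set by ketoreductase reduction of a β-keto ester and C2 by Fráter–Seebach anti-methylation; the ester is reduced and silylated before ring closure.
5. The oxetane comes from geraniol: Sharpless epoxidation (first stereocentre, C6), hydride opening to the 1,3-diol, Williamson closure, ozonolysis. Ring order: oxetane (temporary, step 3), then 1,2-dioxane (step 13).

Atom labels (target chain): C1 = CO2H, C2 = CHMe, C3 = dioxane CH, C6 = dioxane quaternary C, C7 = CH2, C8=C9 = E-olefin, C10 = carbinol C.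
Assumption: an (R)-selective ketoreductase that accepts keto ester 9 is taken from a commercial screening panel.

**Route**

Step 1
Reactants: 1 geraniol, (2E)-3,7-dimethylocta-2,6-dien-1-ol
Product: 2 [(2R,3R)-3-methyl-3-(4-methylpent-3-en-1-yl)oxiran-2-yl]methanol
Conditions: Ti(OiPr)4 (5 mol%), D-(−)-diethyl tartrate (7 mol%), tBuOOH (anhydrous, 2 equiv), 4 Å MS, CH2Cl2, −20 °C
Reagents that add atoms: tert-butyl hydroperoxide, CC(C)(C)OO
Why: Sharpless asymmetric epoxidation touches only the allylic 2,3-olefin, and the D-tartrate catalyst gives the (2R,3R) epoxide (the L-tartrate is known to give 2S,3S), which sets C6 as the first stereocentre.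

Step 2
Reactants: 2 [(2R,3R)-3-methyl-3-(4-methylpent-3-en-1-yl)oxiran-2-yl]methanol
Product: 3 (3R)-3,7-dimethyloct-6-ene-1,3-diol
Conditions: NaAlH2(OCH2CH2OCH3)2, THF, 0 °C to rt
Reagents that add atoms: none
Why: Hydroxyl-directed hydride opening of the 2,3-epoxy alcohol at C2 gives the 1,3-diol, and the tertiary C–O bond is untouched so the configuration is retained.

Step 3
Reactants: 3 (3R)-3,7-dimethyloct-6-ene-1,3-diol
Product: 5 (2R)-2-methyl-2-(4-methylpent-3-en-1-yl)oxetane, via (3R)-3-hydroxy-3,7-dimethyloct-6-en-1-yl tosylate 4 (not isolated)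
Conditions: n-BuLi (1.0 equiv), THF, 0 °C; TsCl (1.0 equiv), 0 °C to rt; n-BuLi (1.0 equiv), 0 to 60 °C
Reagents that add atoms: none
Why: The primary alkoxide is sulfonylated selectively and the tertiary alkoxide then closes the ring by intramolecular Williamson etherification (4-exo-tet) without touching the stereocentre.

Step 4
Reactants: 5 (2R)-2-methyl-2-(4-methylpent-3-en-1-yl)oxetane
Product: 7 3-[(2R)-2-methyloxetan-2-yl]propanal, via secondary ozonide 6 (not isolated)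
Conditions: O3, CH2Cl2, −78 °C; then PPh3, −78 °C to rt
Reagents that add atoms: ozone, [O-][O+]=O
Why: Ozonolysis of the trisubstituted olefin with reductive work-up exposes the C3 aldehyde, and the oxetane is inert to both reagents.

Step 5
Reactants: 7 3-[(2R)-2-methyloxetan-2-yl]propanal
Product: 8 ethyl (3RS)-3-hydroxy-5-[(2R)-2-methyloxetan-2-yl]pentanoate (both C3 epimers)
Conditions: LiN(iPr)2, EtOAc, THF, −78 °C; then 7; aqueous NH4Cl
Reagents that add atoms: ethyl acetate, CCOC(C)=O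
Why: Acetate aldol addition of the lithium enolate builds C1–C2, and the unselective carbinol centre is erased in step 6.

Step 6
Reactants: 8 ethyl (3RS)-3-hydroxy-5-[(2R)-2-methyloxetan-2-yl]pentanoate
Product: 9 ethyl 5-[(2R)-2-methyloxetan-2-yl]-3-oxopentanoate
Conditions: Dess–Martin periodinane, NaHCO3, CH2Cl2, 0 °C to rt
Reagents that add atoms: none
Why: Buffered Dess–Martin oxidation gives the β-keto ester under neutral conditions that leave the oxetane closed.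

Step 7
Reactants: 9 ethyl 5-[(2R)-2-methyloxetan-2-yl]-3-oxopentanoate
Product: 10 ethyl (3R)-3-hydroxy-5-[(2R)-2-methyloxetan-2-yl]pentanoate
Conditions: ketoreductase (R-selective, NADPH-dependent), NADP+ (0.5 mol%), iPrOH (10 vol%), KH2PO4/K2HPO4 buffer (0.1 M, pH 7.0), 30 °C
Reagents that add atoms: none
Why: Enzymatic asymmetric reduction of the β-keto ester by a ketoreductase, with isopropanol recycling the cofactor, delivers hydride to one carbonyl face and sets C3 as R in neutral water that spares the oxetane and the ester.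

Step 8
Reactants: 10 ethyl (3R)-3-hydroxy-5-[(2R)-2-methyloxetan-2-yl]pentanoate
Product: 11 ethyl (2R,3R)-3-hydroxy-2-methyl-5-[(2R)-2-methyloxetan-2-yl]pentanoate
Conditions: LiN(iPr)2 (2.2 equiv), THF, −78 to −20 °C; MeI, DMPU, −78 to 0 °C
Reagents that add atoms: iodomethane, CI
Why: Fráter–Seebach alkylation of the chelated alkoxide–enolate dianion puts the methyl on the face opposite the C3 substituent, giving the 2,3-anti product (dr about 95:5) and setting C2.

Step 9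
Reactants: 11 ethyl (2R,3R)-3-hydroxy-2-methyl-5-[(2R)-2-methyloxetan-2-yl]pentanoate
Product: 12 (2S,3R)-2-methyl-5-[(2R)-2-methyloxetan-2-yl]pentane-1,3-diol
Conditions: LiAlH4, THF, 0 °C
Reagents that add atoms: none
Why: Hydride reduction of the ester removes the acidic α-hydrogen before the base-mediated ring closure (the C2 descriptor changes only through CIP priority), and the oxetane is not opened at 0 °C.

Step 10
Reactants: 12 (2S,3R)-2-methyl-5-[(2R)-2-methyloxetan-2-yl]pentane-1,3-diol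
Product: 13 (2S,3R)-1-[(tert-butyldiphenylsilyl)oxy]-2-methyl-5-[(2R)-2-methyloxetan-2-yl]pentan-3-ol
Conditions: tBuPh2SiCl (1.05 equiv), imidazole, CH2Cl2, 0 °C
Reagents that add atoms: tert-butyl(chloro)diphenylsilane, CC(C)(C)[Si](Cl)(c1ccccc1)c1ccccc1
Why: The bulky silyl chloride protects the primary hydroxyl selectively over the hindered secondary one.

Step 11
Reactants: 13 (2S,3R)-1-[(tert-butyldiphenylsilyl)oxy]-2-methyl-5-[(2R)-2-methyloxetan-2-yl]pentan-3-ol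
Product: 14 (2S,3R)-1-[(tert-butyldiphenylsilyl)oxy]-2-methyl-5-[(2R)-2-methyloxetan-2-yl]pentan-3-yl methanesulfonate
Conditions: MsCl, Et3N, CH2Cl2, 0 °C
Reagents that add atoms: methanesulfonyl chloride, CS(=O)(=O)Cl
Why: O-Sulfonylation activates C3 with retention because only the O–H bond reacts.

Step 12
Reactants: 14 (2S,3R)-1-[(tert-butyldiphenylsilyl)oxy]-2-methyl-5-[(2R)-2-methyloxetan-2-yl]pentan-3-yl methanesulfonate
Product: 15 (2S,3R,6S)-1-[(tert-butyldiphenylsilyl)oxy]-6-hydroperoxy-8-hydroxy-2,6-dimethyloctan-3-yl methanesulfonate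
Conditions: H2O2 (anhydrous, about 2 M in Et2O, 10 equiv), Me3SiOTf (0.2 equiv), Et2O, −78 to 0 °C
Reagents that add atoms: hydrogen peroxide, OO
Why: Lewis-acid-promoted perhydrolysis of the 2,2-disubstituted oxetane lets H2O2 attack the tertiary carbon from the back (inversion, R oxetane to 6S hydroperoxide) and frees the C8 hydroxyl, while the mesylate and silyl ether are inert.

Step 13
Reactants: 15 (2S,3R,6S)-1-[(tert-butyldiphenylsilyl)oxy]-6-hydroperoxy-8-hydroxy-2,6-dimethyloctan-3-yl methanesulfonate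
Product: 16 2-[(3S,6S)-6-{(2S)-1-[(tert-butyldiphenylsilyl)oxy]propan-2-yl}-3-methyl-1,2-dioxan-3-yl]ethan-1-ol
Conditions: KOtBu (1.1 equiv), 18-crown-6, toluene, 0 °C to rt
Reagents that add atoms: none
Why: Intramolecular alkylation of the hydroperoxide (6-exo-tet SN2) on the secondary mesylate closes the 1,2-dioxane with inversion at C3 (3R mesylate to 3S peroxide), and only the more acidic OOH is deprotonated.

Step 14
Reactants: 16 2-[(3S,6S)-6-{(2S)-1-[(tert-butyldiphenylsilyl)oxy]propan-2-yl}-3-methyl-1,2-dioxan-3-yl]ethan-1-ol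
Product: 17 2-[(3S,6S)-6-{(2S)-1-[(tert-butyldiphenylsilyl)oxy]propan-2-yl}-3-methyl-1,2-dioxan-3-yl]acetaldehyde
Conditions: Dess–Martin periodinane, NaHCO3, CH2Cl2, 0 °C
Reagents that add atoms: none
Why: Dess–Martin oxidation is neutral and metal-free, so the dialkyl peroxide and silyl ether survive.

Step 15
Reactants: 17 2-[(3S,6S)-6-{(2S)-1-[(tert-butyldiphenylsilyl)oxy]propan-2-yl}-3-methyl-1,2-dioxan-3-yl]acetaldehyde
Product: 18 tert-butyl{(2S)-2-[(3S,6S)-6-methyl-6-(prop-2-en-1-yl)-1,2-dioxan-3-yl]propoxy}diphenylsilane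
Conditions: Ph3PCH3Br, KN(SiMe3)2, THF, 0 °C; then 17, −78 to 0 °C
Reagents that add atoms: methyltriphenylphosphonium bromide, C[P+](c1ccccc1)(c1ccccc1)c1ccccc1.[Br-]
Why: Wittig methylenation at low temperature is faster than β-elimination of the peroxide, and the quaternary C6 cannot epimerise.

Step 16
Reactants: 19 dihydro-β-ionone, 4-(2,6,6-trimethylcyclohex-1-en-1-yl)butan-2-one
Product: 20 ethyl (2E)-3-methyl-5-(2,6,6-trimethylcyclohex-1-en-1-yl)pent-2-enoate
Conditions: (EtO)2P(O)CH2CO2Et, NaH, THF, 0 °C to reflux; E isomer separated on SiO2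
Reagents that add atoms: triethyl phosphonoacetate, CCOC(=O)CP(=O)(OCC)OCC
Why: Horner–Wadsworth–Emmons olefination of the methyl ketone gives mainly the E enoate (about 5:1), and the minor Z isomer is removed by chromatography.

Step 17
Reactants: 20 ethyl (2E)-3-methyl-5-(2,6,6-trimethylcyclohex-1-en-1-yl)pent-2-enoate
Product: 21 (2E)-3-methyl-5-(2,6,6-trimethylcyclohex-1-en-1-yl)pent-2-en-1-ol
Conditions: iBu2AlH (2.2 equiv), CH2Cl2, −78 °C
Reagents that add atoms: none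
Why: 1,2-Reduction of the enoate gives the allylic alcohol with the olefin geometry unchanged.

Step 18
Reactants: 21 (2E)-3-methyl-5-(2,6,6-trimethylcyclohex-1-en-1-yl)pent-2-en-1-ol
Product: 22 {(2S,3S)-3-methyl-3-[2-(2,6,6-trimethylcyclohex-1-en-1-yl)ethyl]oxiran-2-yl}methanol
Conditions: Ti(OiPr)4 (10 mol%), L-(+)-diethyl tartrate (12 mol%), tBuOOH (anhydrous), 4 Å MS, CH2Cl2, −20 °C
Reagents that add atoms: tert-butyl hydroperoxide, CC(C)(C)OO
Why: Sharpless asymmetric epoxidation with the L-tartrate gives the (2S,3S) epoxy alcohol, as with geraniol, which sets C10, and the tetrasubstituted ring olefin is not an allylic alcohol and stays intact.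

Step 19
Reactants: 22 {(2S,3S)-3-methyl-3-[2-(2,6,6-trimethylcyclohex-1-en-1-yl)ethyl]oxiran-2-yl}methanol
Product: 23 (2R,3S)-2-(iodomethyl)-3-methyl-3-[2-(2,6,6-trimethylcyclohex-1-en-1-yl)ethyl]oxirane
Conditions: I2, PPh3, imidazole, Et2O/MeCN (3:1), 0 °C
Reagents that add atoms: iodine, II
Why: Appel-type iodination of the primary alcohol leaves both stereocentres untouched (the descriptor at the oxirane CH changes only through CIP priority).

Step 20
Reactants: 23 (2R,3S)-2-(iodomethyl)-3-methyl-3-[2-(2,6,6-trimethylcyclohex-1-en-1-yl)ethyl]oxirane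
Product: 24 (3S)-3-methyl-5-(2,6,6-trimethylcyclohex-1-en-1-yl)pent-1-en-3-ol
Conditions: Zn dust, AcOH, EtOH, rt
Reagents that add atoms: none
Why: Zinc insertion and β-elimination open the epoxy iodide reductively to the tertiary allylic alcohol, and the C10–O bond is retained so C10 stays S.

Step 21
Reactants: 18 tert-butyl{(2S)-2-[(3S,6S)-6-methyl-6-(prop-2-en-1-yl)-1,2-dioxan-3-yl]propoxy}diphenylsilane; 24 (3S)-3-methyl-5-(2,6,6-trimethylcyclohex-1-en-1-yl)pent-1-en-3-ol (3 equiv)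
Product: 25 tert-butyl{(2S)-2-[(3S,6S)-6-[(2E,4S)-4-hydroxy-4-methyl-6-(2,6,6-trimethylcyclohex-1-en-1-yl)hex-2-en-1-yl]-6-methyl-1,2-dioxan-3-yl]propoxy}diphenylsilane
Conditions: second-generation Hoveyda–Grubbs catalyst RuCl2(=CH-C6H4-2-OiPr)(H2IMes) (10 mol%), CH2Cl2, 40 °C, argon sparge
Reagents that add atoms: none
Why: Olefin cross-metathesis joins the terminal allyl group to the hindered tertiary allylic alcohol (which homodimerises slowly and is used in excess) with thermodynamic E-selectivity, while the tetrasubstituted ring olefin and the dialkyl peroxide do not react with the ruthenium carbene.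

Step 22
Reactants: 25 tert-butyl{(2S)-2-[(3S,6S)-6-[(2E,4S)-4-hydroxy-4-methyl-6-(2,6,6-trimethylcyclohex-1-en-1-yl)hex-2-en-1-yl]-6-methyl-1,2-dioxan-3-yl]propoxy}diphenylsilane
Product: 26 (2S)-2-[(3S,6S)-6-[(2E,4S)-4-hydroxy-4-methyl-6-(2,6,6-trimethylcyclohex-1-en-1-yl)hex-2-en-1-yl]-6-methyl-1,2-dioxan-3-yl]propan-1-ol
Conditions: Bu4NF, AcOH (1:1), THF, 0 °C to rt
Reagents that add atoms: none
Why: Fluoride desilylation buffered with acetic acid frees the primary alcohol without base-induced cleavage of the peroxide or ionisation of the tertiary allylic alcohol.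

Step 23
Reactants: 26 (2S)-2-[(3S,6S)-6-[(2E,4S)-4-hydroxy-4-methyl-6-(2,6,6-trimethylcyclohex-1-en-1-yl)hex-2-en-1-yl]-6-methyl-1,2-dioxan-3-yl]propan-1-ol
Product: 28 (2R)-2-[(3S,6S)-6-[(2E,4S)-4-hydroxy-4-methyl-6-(2,6,6-trimethylcyclohex-1-en-1-yl)hex-2-en-1-yl]-6-methyl-1,2-dioxan-3-yl]propanoic acid (target), via C1 aldehyde 27 (not isolated)
Conditions: TEMPO (10 mol%), PhI(OAc)2, CH2Cl2, rt; then NaClO2, NaH2PO4, 2-methyl-2-butene, tBuOH/H2O, 0 °C
Reagents that add atoms: sodium chlorite, [Na+].[O-]Cl=O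
Why: Oxoammonium oxidation takes only the primary alcohol to the aldehyde and Pinnick oxidation carries it on to the acid under near-neutral conditions that avoid C2 epimerisation, with 2-methyl-2-butene scavenging HOCl to protect the olefins.

**Compound list**
1 | geraniol, (2E)-3,7-dimethylocta-2,6-dien-1-ol | CC(C)=CCC/C(C)=C/CO | starting material
2 | [(2R,3R)-3-methyl-3-(4-methylpent-3-en-1-yl)oxiran-2-yl]methanol | C[C@]1(CCC=C(C)C)O[C@@H]1CO | intermediate
3 | (3R)-3,7-dimethyloct-6-ene-1,3-diol | C[C@@](O)(CCC=C(C)C)CCO | intermediate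
4 | (3R)-3-hydroxy-3,7-dimethyloct-6-en-1-yl 4-methylbenzenesulfonate (not isolated) | C[C@@](O)(CCC=C(C)C)CCOS(=O)(=O)c1ccc(C)cc1 | intermediate
5 | (2R)-2-methyl-2-(4-methylpent-3-en-1-yl)oxetane | C[C@@]1(CCC=C(C)C)CCO1 | intermediate
6 | 3,3-dimethyl-5-{2-[(2R)-2-methyloxetan-2-yl]ethyl}-1,2,4-trioxolane, both C5 epimers (not isolated) | C[C@@]1(CCC2OOC(C)(C)O2)CCO1 | intermediate
7 | 3-[(2R)-2-methyloxetan-2-yl]propanal | C[C@@]1(CCC=O)CCO1 | intermediate
8 | ethyl (3RS)-3-hydroxy-5-[(2R)-2-methyloxetan-2-yl]pentanoate | C[C@@]1(CCC(O)CC(=O)OCC)CCO1 | intermediate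
9 | ethyl 5-[(2R)-2-methyloxetan-2-yl]-3-oxopentanoate | C[C@@]1(CCC(=O)CC(=O)OCC)CCO1 | intermediate
10 | ethyl (3R)-3-hydroxy-5-[(2R)-2-methyloxetan-2-yl]pentanoate | C[C@@]1(CC[C@@H](O)CC(=O)OCC)CCO1 | intermediate
11 | ethyl (2R,3R)-3-hydroxy-2-methyl-5-[(2R)-2-methyloxetan-2-yl]pentanoate | C[C@@]1(CC[C@@H](O)[C@@H](C)C(=O)OCC)CCO1 | intermediate
12 | (2S,3R)-2-methyl-5-[(2R)-2-methyloxetan-2-yl]pentane-1,3-diol | C[C@@]1(CC[C@@H](O)[C@@H](C)CO)CCO1 | intermediate
13 | (2S,3R)-1-[(tert-butyldiphenylsilyl)oxy]-2-methyl-5-[(2R)-2-methyloxetan-2-yl]pentan-3-ol | C[C@@]1(CC[C@@H](O)[C@@H](C)CO[Si](c2ccccc2)(c2ccccc2)C(C)(C)C)CCO1 | intermediate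
14 | (2S,3R)-1-[(tert-butyldiphenylsilyl)oxy]-2-methyl-5-[(2R)-2-methyloxetan-2-yl]pentan-3-yl methanesulfonate | C[C@@]1(CC[C@@H](OS(C)(=O)=O)[C@@H](C)CO[Si](c2ccccc2)(c2ccccc2)C(C)(C)C)CCO1 | intermediate
15 | (2S,3R,6S)-1-[(tert-butyldiphenylsilyl)oxy]-6-hydroperoxy-8-hydroxy-2,6-dimethyloctan-3-yl methanesulfonate | OCC[C@@](C)(OO)CC[C@@H](OS(C)(=O)=O)[C@@H](C)CO[Si](c1ccccc1)(c1ccccc1)C(C)(C)C | intermediate
16 | 2-[(3S,6S)-6-{(2S)-1-[(tert-butyldiphenylsilyl)oxy]propan-2-yl}-3-methyl-1,2-dioxan-3-yl]ethan-1-ol | OCC[C@]1(C)CC[C@@H]([C@@H](C)CO[Si](c2ccccc2)(c2ccccc2)C(C)(C)C)OO1 | intermediate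
17 | 2-[(3S,6S)-6-{(2S)-1-[(tert-butyldiphenylsilyl)oxy]propan-2-yl}-3-methyl-1,2-dioxan-3-yl]acetaldehyde | O=CC[C@]1(C)CC[C@@H]([C@@H](C)CO[Si](c2ccccc2)(c2ccccc2)C(C)(C)C)OO1 | intermediate
18 | tert-butyl{(2S)-2-[(3S,6S)-6-methyl-6-(prop-2-en-1-yl)-1,2-dioxan-3-yl]propoxy}diphenylsilane | C=CC[C@]1(C)CC[C@@H]([C@@H](C)CO[Si](c2ccccc2)(c2ccccc2)C(C)(C)C)OO1 | intermediate
19 | dihydro-β-ionone, 4-(2,6,6-trimethylcyclohex-1-en-1-yl)butan-2-one | CC(=O)CCC1=C(C)CCCC1(C)C | starting material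
20 | ethyl (2E)-3-methyl-5-(2,6,6-trimethylcyclohex-1-en-1-yl)pent-2-enoate | CCOC(=O)/C=C(\C)CCC1=C(C)CCCC1(C)C | intermediate
21 | (2E)-3-methyl-5-(2,6,6-trimethylcyclohex-1-en-1-yl)pent-2-en-1-ol | OC/C=C(\C)CCC1=C(C)CCCC1(C)C | intermediate
22 | {(2S,3S)-3-methyl-3-[2-(2,6,6-trimethylcyclohex-1-en-1-yl)ethyl]oxiran-2-yl}methanol | CC1=C(CC[C@]2(C)O[C@H]2CO)C(C)(C)CCC1 | intermediate
23 | (2R,3S)-2-(iodomethyl)-3-methyl-3-[2-(2,6,6-trimethylcyclohex-1-en-1-yl)ethyl]oxirane | CC1=C(CC[C@]2(C)O[C@H]2CI)C(C)(C)CCC1 | intermediate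
24 | (3S)-3-methyl-5-(2,6,6-trimethylcyclohex-1-en-1-yl)pent-1-en-3-ol | CC1=C(CC[C@](C)(O)C=C)C(C)(C)CCC1 | intermediate
25 | tert-butyl{(2S)-2-[(3S,6S)-6-[(2E,4S)-4-hydroxy-4-methyl-6-(2,6,6-trimethylcyclohex-1-en-1-yl)hex-2-en-1-yl]-6-methyl-1,2-dioxan-3-yl]propoxy}diphenylsilane | CC1=C(CC[C@](C)(O)/C=C/C[C@]2(C)CC[C@@H]([C@@H](C)CO[Si](c3ccccc3)(c3ccccc3)C(C)(C)C)OO2)C(C)(C)CCC1 | intermediate
26 | (2S)-2-[(3S,6S)-6-[(2E,4S)-4-hydroxy-4-methyl-6-(2,6,6-trimethylcyclohex-1-en-1-yl)hex-2-en-1-yl]-6-methyl-1,2-dioxan-3-yl]propan-1-ol | CC1=C(CC[C@](C)(O)/C=C/C[C@]2(C)CC[C@@H]([C@@H](C)CO)OO2)C(C)(C)CCC1 | intermediate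
27 | (2R)-2-[(3S,6S)-6-[(2E,4S)-4-hydroxy-4-methyl-6-(2,6,6-trimethylcyclohex-1-en-1-yl)hex-2-en-1-yl]-6-methyl-1,2-dioxan-3-yl]propanal (not isolated) | CC1=C(CC[C@](C)(O)/C=C/C[C@]2(C)CC[C@@H]([C@@H](C)C=O)OO2)C(C)(C)CCC1 | intermediate
28 | (2R)-2-[(3S,6S)-6-[(2E,4S)-4-hydroxy-4-methyl-6-(2,6,6-trimethylcyclohex-1-en-1-yl)hex-2-en-1-yl]-6-methyl-1,2-dioxan-3-yl]propanoic acid | CC1=C(CC[C@](C)(O)/C=C/C[C@]2(C)CC[C@@H]([C@@H](C)C(=O)O)OO2)C(C)(C)CCC1 | target

**Step count**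
Total: 23 steps. Longest linear sequence: 18 steps (steps 1–15 and 21–23, from geraniol); fragment 2 takes 5 steps (16–20).

**Three steps most likely to fail**

Step 12 (intermolecular perhydrolysis of the oxetane). Yields of this opening are moderate and any ionisation at C6 would erode the stereocentre. The fallback reverses the order of the two C–O bond formations; it sets out from 14 and comes back at 16, so it also replaces step 13. The mesylate of 14 is displaced by 2-methoxypropan-2-yl hydroperoxide with CsOH·H2O in DMF (SN2, inversion at C3) to give tert-butyl{[(2S,3S)-3-[(2-methoxypropan-2-yl)peroxy]-2-methyl-5-[(2R)-2-methyloxetan-2-yl]pentyl]oxy}diphenylsilane F1. Aqueous AcOH in THF unmasks (2S,3S)-1-[(tert-butyldiphenylsilyl)oxy]-2-methyl-5-[(2R)-2-methyloxetan-2-yl]pentan-3-yl hydroperoxide F2. Me3SiOTf (0.1 equiv) in CH2Cl2 at −78 °C then makes the hydroperoxide open the oxetane intramolecularly at its tertiary carbon (6-exo, inversion at C6), giving 16.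

Step 21 (cross-metathesis). The tertiary allylic alcohol is hindered and the catalyst must work beside a peroxide. The fallback is a Julia–Kocienski union; it sets out from 16 and 24 and comes back at 25, bypassing 17 and 18.
- Mitsunobu thioetherification of 16 with 1-phenyl-1H-tetrazole-5-thiol (PPh3, diisopropyl azodicarboxylate, THF) gives 5-({2-[(3S,6S)-6-{(2S)-1-[(tert-butyldiphenylsilyl)oxy]propan-2-yl}-3-methyl-1,2-dioxan-3-yl]ethyl}sulfanyl)-1-phenyl-1H-tetrazole F3.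
- (NH4)6Mo7O24·4H2O and H2O2 in EtOH oxidise it to 5-({2-[(3S,6S)-6-{(2S)-1-[(tert-butyldiphenylsilyl)oxy]propan-2-yl}-3-methyl-1,2-dioxan-3-yl]ethyl}sulfonyl)-1-phenyl-1H-tetrazole F4.
- In parallel, 24 is silylated (Et3SiOTf, 2,6-lutidine) to triethyl{[(3S)-3-methyl-5-(2,6,6-trimethylcyclohex-1-en-1-yl)pent-1-en-3-yl]oxy}silane F5.
- Its vinyl group is cleaved (OsO4 cat., NaIO4, 2,6-lutidine, dioxane/H2O; the tetrasubstituted ring olefin reacts far more slowly) to (2S)-2-methyl-2-[(triethylsilyl)oxy]-4-(2,6,6-trimethylcyclohex-1-en-1-yl)butanal F6.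
- Deprotonation of F4 with KN(SiMe3)2 in DME at −78 °C and addition of F6 gives the E-olefin tert-butyl{(2S)-2-[(3S,6S)-6-methyl-6-{(2E,4S)-4-methyl-4-[(triethylsilyl)oxy]-6-(2,6,6-trimethylcyclohex-1-en-1-yl)hex-2-en-1-yl}-1,2-dioxan-3-yl]propoxy}diphenylsilane F7.
- HF·pyridine with extra pyridine in THF removes only the triethylsilyl group and gives 25.

Step 23 (oxidation of the fully assembled alcohol). The aldehyde 27 can epimerise at C2 or lose the β-peroxide, and the oxidants meet a tertiary allylic alcohol and an electron-rich olefin. The fallback oxidises before the fragments are joined; it sets out from 18 and comes back at 28. Bu4NF/AcOH in THF gives (2S)-2-[(3S,6S)-6-methyl-6-(prop-2-en-1-yl)-1,2-dioxan-3-yl]propan-1-ol F8. TEMPO/PhI(OAc)2 gives (2R)-2-[(3S,6S)-6-methyl-6-(prop-2-en-1-yl)-1,2-dioxan-3-yl]propanal F9 (not isolated), and NaClO2, NaH2PO4 and 2-methyl-2-butene give (2R)-2-[(3S,6S)-6-methyl-6-(prop-2-en-1-yl)-1,2-dioxan-3-yl]propanoic acid F10. Cross-metathesis of F10 with 24 under the conditions of step 21 then gives 28 as the last step.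

**Further compounds**
F1 | step 12 | tert-butyl{[(2S,3S)-3-[(2-methoxypropan-2-yl)peroxy]-2-methyl-5-[(2R)-2-methyloxetan-2-yl]pentyl]oxy}diphenylsilane | C[C@@]1(CC[C@@H]([C@@H](C)CO[Si](c2ccccc2)(c2ccccc2)C(C)(C)C)OOC(C)(C)OC)CCO1
F2 | step 12 | (2S,3S)-1-[(tert-butyldiphenylsilyl)oxy]-2-methyl-5-[(2R)-2-methyloxetan-2-yl]pentan-3-yl hydroperoxide | C[C@@]1(CC[C@@H]([C@@H](C)CO[Si](c2ccccc2)(c2ccccc2)C(C)(C)C)OO)CCO1
F3 | step 21 | 5-({2-[(3S,6S)-6-{(2S)-1-[(tert-butyldiphenylsilyl)oxy]propan-2-yl}-3-methyl-1,2-dioxan-3-yl]ethyl}sulfanyl)-1-phenyl-1H-tetrazole | c1ccc(cc1)-n1nnnc1SCC[C@]1(C)CC[C@@H]([C@@H](C)CO[Si](c2ccccc2)(c2ccccc2)C(C)(C)C)OO1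
F4 | step 21 | 5-({2-[(3S,6S)-6-{(2S)-1-[(tert-butyldiphenylsilyl)oxy]propan-2-yl}-3-methyl-1,2-dioxan-3-yl]ethyl}sulfonyl)-1-phenyl-1H-tetrazole | c1ccc(cc1)-n1nnnc1S(=O)(=O)CC[C@]1(C)CC[C@@H]([C@@H](C)CO[Si](c2ccccc2)(c2ccccc2)C(C)(C)C)OO1
F5 | step 21 | triethyl{[(3S)-3-methyl-5-(2,6,6-trimethylcyclohex-1-en-1-yl)pent-1-en-3-yl]oxy}silane | CC1=C(CC[C@](C)(O[Si](CC)(CC)CC)C=C)C(C)(C)CCC1
F6 | step 21 | (2S)-2-methyl-2-[(triethylsilyl)oxy]-4-(2,6,6-trimethylcyclohex-1-en-1-yl)butanal | CC1=C(CC[C@](C)(O[Si](CC)(CC)CC)C=O)C(C)(C)CCC1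
F7 | step 21 | tert-butyl{(2S)-2-[(3S,6S)-6-methyl-6-{(2E,4S)-4-methyl-4-[(triethylsilyl)oxy]-6-(2,6,6-trimethylcyclohex-1-en-1-yl)hex-2-en-1-yl}-1,2-dioxan-3-yl]propoxy}diphenylsilane | CC1=C(CC[C@](C)(O[Si](CC)(CC)CC)/C=C/C[C@]2(C)CC[C@@H]([C@@H](C)CO[Si](c3ccccc3)(c3ccccc3)C(C)(C)C)OO2)C(C)(C)CCC1
F8 | step 23 | (2S)-2-[(3S,6S)-6-methyl-6-(prop-2-en-1-yl)-1,2-dioxan-3-yl]propan-1-ol | C=CC[C@]1(C)CC[C@@H]([C@@H](C)CO)OO1
F9 | step 23 | (2R)-2-[(3S,6S)-6-methyl-6-(prop-2-en-1-yl)-1,2-dioxan-3-yl]propanal | C=CC[C@]1(C)CC[C@@H]([C@@H](C)C=O)OO1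
F10 | step 23 | (2R)-2-[(3S,6S)-6-methyl-6-(prop-2-en-1-yl)-1,2-dioxan-3-yl]propanoic acid | C=CC[C@]1(C)CC[C@@H]([C@@H](C)C(=O)O)OO1
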